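Everything rests on closing the cyclobutane (C4–C5–C11–C10) last, by forging C5–C11 inside a cis-fused bicyclo[5.4.0]undecanone. The step exploits that C11 is the only cyclobutane carbon α to the C1 ketone and sits 1,4 to C5 across the C4–C10 fusion bond of the six- and seven-membered rings. Base interconverts the C2 and C11 enolates; only the C11 enolate can reach the backside of an equatorial C5 mesylate (O-alkylation would give a bridgehead enol ether), so the mixture funnels into one 4-exo-tet alkylation. The precursor arises from a Diels–Alder reaction between a 2-siloxypentadiene and an enantiopure 3-methylcycloheptenone made by ene, aldol, Fráter–Seebach and metathesis chemistry.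

Key step: step 14

Numbering used throughout (longipinane-type, applied to all intermediates): C1 ketone carbon; C2 CH2; C3 CH(CH3); cyclobutane C4 (bonded to C3, C5, C10), C5 (bonded to C4, C6, C11), C10 (bonded to C4, C9, C11; carries CH3), C11 (bonded to C1, C5, C10); C6 quaternary (CH3 and C14H2–O); C7 and C8 CH–O; C9 CH2. In this numbering the target is (3R,4S,5S,6S,7S,8S,10R,11R), and all three ester groups are (Z)-2-methylbut-2-enoates (angelates).

Step 1
Reactants: 1 ethyl glyoxylate; 2 2-methylpropene
Product: 3 ethyl (S)-2-hydroxy-4-methylpent-4-enoate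
Conditions: (S)-BINOL/TiCl2(OiPr)2 (10 mol %), 4 Å MS, CH2Cl2, −30 °C
Reagents that add atoms: none
Why: Asymmetric glyoxylate–ene reaction in which the chiral titanium BINOLate activates the aldehyde and the alkene transfers an allylic hydrogen through a six-membered transition state, setting the future C8 carbinol; the (S)-ligand is expected to give the (S)-alcohol.

Step 2
Reactants: 3 ethyl (S)-2-hydroxy-4-methylpent-4-enoate
Product: 4 ethyl (S)-2-(benzyloxy)-4-methylpent-4-enoate
Conditions: BnOC(=NH)CCl3, TfOH (cat.), cyclohexane/CH2Cl2, rt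
Reagents that add atoms: benzyl 2,2,2-trichloroacetimidate, N=C(OCc1ccccc1)C(Cl)(Cl)Cl
Why: Acid-catalysed trichloroacetimidate O-benzylation avoids base, so the α-stereocentre should be untouched, and installs the chelating ether needed in step 4.

Step 3
Reactants: 4 ethyl (S)-2-(benzyloxy)-4-methylpent-4-enoate
Product: 5 (S)-2-(benzyloxy)-4-methylpent-4-enal
Conditions: i-Bu2AlH, CH2Cl2, −78 °C; aq. potassium sodium tartrate
Reagents that add atoms: none
Why: Partial ester reduction at low temperature should stop at the aluminium hemiacetal, which releases the α-benzyloxy aldehyde on work-up; it is used crude to avoid epimerisation.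

Step 4
Reactants: 5 (S)-2-(benzyloxy)-4-methylpent-4-enal; 6 1-methoxy-1-(trimethylsilyloxy)prop-1-ene
Product: 7 methyl (3S,4S)-4-(benzyloxy)-3-hydroxy-2,6-dimethylhept-6-enoate (both C2 epimers)
Conditions: MgBr2·OEt2, CH2Cl2, −78 → −20 °C; aq. HCl work-up
Reagents that add atoms: none
Why: Chelation-controlled Mukaiyama aldol addition in which MgBr2 bridges the aldehyde and benzyloxy oxygens and the ketene acetal attacks the face opposite the C9 chain, giving the 3,4-syn pattern (the future trans C7/C8 diol); the C2 configuration is erased in step 5.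

Step 5
Reactants: 7 methyl (3S,4S)-4-(benzyloxy)-3-hydroxy-2,6-dimethylhept-6-enoate; 8 acrolein
Product: 10 methyl (2R,3S,4S)-4-(benzyloxy)-3-hydroxy-2-(1-hydroxyprop-2-en-1-yl)-2,6-dimethylhept-6-enoate, via dilithium enolate-alkoxide 9 (not isolated)
Conditions: LiN(i-Pr)2 (2.3 equiv), THF, −78 → −20 °C; acrolein, −78 °C; AcOH
Reagents that add atoms: none
Why: Fráter–Seebach aldol addition in which the lithium-chelated enolate-alkoxide is attacked by acrolein (1,2-addition) on the face opposite the C7 substituent, so quaternary C6 is set stereoconvergently from both C6 epimers of 7; the epimers at the new carbinol (C5) converge in step 8.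

Step 6
Reactants: 10 methyl (2R,3S,4S)-4-(benzyloxy)-3-hydroxy-2-(1-hydroxyprop-2-en-1-yl)-2,6-dimethylhept-6-enoate
Product: 11 methyl (1R,6S,7S)-6-(benzyloxy)-2,7-dihydroxy-1,4-dimethylcyclohept-3-ene-1-carboxylate (both C2 epimers)
Conditions: second-generation Grubbs catalyst (H2IMes)(PCy3)Cl2Ru=CHPh (5 mol %), CH2Cl2, 40 °C
Reagents that add atoms: none
Why: Ring-closing metathesis of the vinyl carbinol with the 1,1-disubstituted alkene should close the seven-membered ring as the trisubstituted C4=C10 olefin, helped by the quaternary C6 and driven by loss of ethylene.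

Step 7
Reactants: 11 methyl (1R,6S,7S)-6-(benzyloxy)-2,7-dihydroxy-1,4-dimethylcyclohept-3-ene-1-carboxylate
Product: 12 (1S,2R,7S)-7-(benzyloxy)-2-(hydroxymethyl)-2,5-dimethylcyclohept-4-ene-1,3-diol (both C3 epimers)
Conditions: LiAlH4, THF, 0 °C → reflux
Reagents that add atoms: none
Why: Hydride reduction of the hindered α-quaternary ester should give the neopentyl C14 alcohol without touching the allylic alcohol or the alkene.

Step 8
Reactants: 12 (1S,2R,7S)-7-(benzyloxy)-2-(hydroxymethyl)-2,5-dimethylcyclohept-4-ene-1,3-diol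
Product: 13 (5S,6S,7S)-5-(benzyloxy)-6-hydroxy-7-(hydroxymethyl)-3,7-dimethylcyclohept-2-en-1-one
Conditions: MnO2 (excess), CH2Cl2, rt
Reagents that add atoms: none
Why: MnO2 oxidises only the allylic C5 hydroxyl, converging both C5 epimers on one enone and leaving the saturated C7 and C14 hydroxyls.

Step 9
Reactants: 13 (5S,6S,7S)-5-(benzyloxy)-6-hydroxy-7-(hydroxymethyl)-3,7-dimethylcyclohept-2-en-1-one
Product: 14 (5S,6S,7S)-5,6-bis(benzyloxy)-7-[(benzyloxy)methyl]-3,7-dimethylcyclohept-2-en-1-one
Conditions: BnOC(=NH)CCl3 (3 equiv), TfOH (cat.), cyclohexane/CH2Cl2, 0 °C → rt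
Reagents that add atoms: benzyl 2,2,2-trichloroacetimidate, N=C(OCc1ccccc1)C(Cl)(Cl)Cl
Why: Acid-catalysed imidate benzylation protects both hydroxyls without base (which would trigger retro-aldol cleavage of these β-hydroxy ketones), and the benzyl ethers are inert to the acid of step 11 and block fragmentation in step 14.

Step 10
Reactants: 15 (E)-pent-3-en-2-one
Product: 16 (E)-2-(tert-butyldimethylsilyloxy)penta-1,3-diene
Conditions: TBSOTf, Et3N, Et2O, 0 °C
Reagents that add atoms: tert-butyldimethylsilyl triflate, CC(C)(C)[Si](C)(C)OS(=O)(=O)C(F)(F)F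
Why: Soft enolisation (silyl activation of the carbonyl, deprotonation of the methyl group) should give the cross-conjugated 2-siloxy diene with the (E)-propenyl unit intact.

Step 11
Reactants: 14 (5S,6S,7S)-5,6-bis(benzyloxy)-7-[(benzyloxy)methyl]-3,7-dimethylcyclohept-2-en-1-one; 16 (E)-2-(tert-butyldimethylsilyloxy)penta-1,3-diene
Product: 17 cis-fused bicyclic C5 ketone with C1=C2 silyl enol ether
Conditions: Tf2NH (10 mol %), CH2Cl2, −78 → −40 °C; Et3N quench
Reagents that add atoms: none
Why: Acid-catalysed Diels–Alder reaction of a 2-siloxy diene with a β,β-disubstituted cycloalkenone, in which the nucleophilic C11 terminus bonds to the β-carbon C10, the cis-alkene gives the cis fusion (H-4/CH3-10), the endo transition state places CH3-3 cis to C5, and the diene approaches the face opposite the pseudoaxial C6 methyl (held axial by the trans-diequatorial C7/C8 benzyloxy groups).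

Step 12
Reactants: 17 cis-fused bicyclic C5 ketone with C1=C2 silyl enol ether
Product: 19 bicyclic C5-hydroxy C1-ketone, via C5 alcohol silyl enol ether 18 (not isolated)
Conditions: SmI2, H2O, Et3N, THF, rt; then 1 M HCl, THF, rt
Reagents that add atoms: none
Why: Single-electron (ketyl) reduction under thermodynamic control should give the equatorial C5 alcohol, cis to CH3-6 (the axial epimer would be 1,3-diaxial to the C10–C11 bond), and dilute acid then hydrolyses the silyl enol ether to the C1 ketone.

Step 13
Reactants: 19 bicyclic C5-hydroxy C1-ketone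
Product: 20 bicyclic C5-mesyloxy C1-ketone
Conditions: MsCl, Et3N, DMAP (cat.), CH2Cl2, 0 °C
Reagents that add atoms: methanesulfonyl chloride, CS(=O)(=O)Cl
Why: Sulfonylation through the sulfene tolerates the neopentyl environment of the C5 hydroxyl and proceeds with retention at C5.

Step 14
Reactants: 20 bicyclic C5-mesyloxy C1-ketone
Product: 22 tricyclic ketone tribenzyl ether, via potassium C1(11)-enolate 21 (not isolated)
Conditions: KOtBu (3 equiv), t-BuOH/THF, 0 → 50 °C
Reagents that add atoms: none
Why: tert-Butoxide reversibly deprotonates C2 and C11 of the C1 ketone, and the C11 enolate attacks C5 from the face opposite the mesylate in an intramolecular SN2 alkylation (4-exo-tet) that closes the cyclobutane C4–C5–C11–C10. The closest known reaction type is the intramolecular ketone-enolate alkylation of ring-fused keto sulfonates used to close the bridged cyclobutanes of copaene- and longipinene-type sesquiterpenes. C5 is set by inversion and C11 by the cis ring fusion, because the axial C10–C11 bond can only bridge to C5 on the face it already occupies. Regioselectivity is secured by a Curtin–Hammett funnel: in the all-equatorial conformer the C5–O bond is antiperiplanar to C4–C10 and gauche to C4–C3, so only the C11 enolate has a trajectory into σ*(C5–O) while the C2 enolate merely equilibrates. O-Alkylation would create a bridgehead (anti-Bredt) enol ether, E2 elimination lacks an antiperiplanar β-hydrogen (C6 is quaternary, H-4 is gauche), and Grob-type fragmentation is blocked by the benzyl ethers at O7 and O14. The product cannot revert or epimerise because C11 becomes a non-enolisable bridgehead.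

Step 15
Reactants: 22 tricyclic ketone tribenzyl ether
Product: 23 7,8,14-trihydroxylongipinan-1-one
Conditions: H2 (1 atm), Pd(OH)2/C, EtOAc/EtOH, rt
Reagents that add atoms: none
Why: Hydrogenolysis should cleave the three benzyl ethers while the hindered saturated ketone and the cyclobutane stay inert under these neutral conditions.

Step 16
Reactants: 23 7,8,14-trihydroxylongipinan-1-one
Product: 24 CNP0214984.1 (7,8,14-tris(angeloyloxy)longipinan-1-one)
Conditions: angelic acid (6 equiv), 2,4,6-trichlorobenzoyl chloride (6 equiv), Et3N (7 equiv), toluene, rt; then 23, toluene, 80 °C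
Reagents that add atoms: angelic acid, C/C=C(/C)C(=O)O; angelic 2,4,6-trichlorobenzoic anhydride, C/C=C(/C)C(=O)OC(=O)c1c(Cl)cc(Cl)cc1Cl
Why: Yamaguchi-type esterification in which the excess angelic acid is first converted in the flask into its mixed anhydride with 2,4,6-trichlorobenzoic acid, and three molecules of this acyl donor then acylate the C14, C8 and C7 hydroxyls at the less hindered angeloyl carbonyl; omitting a nucleophilic catalyst avoids Z→E isomerisation to tiglates, and no stereocentre is touched.

**Compound list**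

1 | ethyl glyoxylate | CCOC(=O)C=O | starting material
2 | 2-methylpropene (isobutylene) | CC(C)=C | starting material
3 | ethyl (S)-2-hydroxy-4-methylpent-4-enoate | CCOC(=O)[C@@H](O)CC(C)=C | intermediate
4 | ethyl (S)-2-(benzyloxy)-4-methylpent-4-enoate | CCOC(=O)[C@@H](OCc1ccccc1)CC(C)=C | intermediate
5 | (S)-2-(benzyloxy)-4-methylpent-4-enal | O=C[C@@H](OCc1ccccc1)CC(C)=C | intermediate
6 | 1-methoxy-1-(trimethylsilyloxy)prop-1-ene (E/Z mixture) | COC(=CC)O[Si](C)(C)C | starting material
7 | methyl (3S,4S)-4-(benzyloxy)-3-hydroxy-2,6-dimethylhept-6-enoate (both C2 epimers) | COC(=O)C(C)[C@H](O)[C@@H](OCc1ccccc1)CC(C)=C | intermediate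
8 | acrolein (prop-2-enal) | C=CC=O | starting material
9 | dilithium enolate-alkoxide of 7 (not isolated) | COC([O-])=C(C)[C@H]([O-])[C@@H](OCc1ccccc1)CC(C)=C.[Li+].[Li+] | intermediate
10 | methyl (2R,3S,4S)-4-(benzyloxy)-3-hydroxy-2-(1-hydroxyprop-2-en-1-yl)-2,6-dimethylhept-6-enoate (both epimers at the hydroxyallyl carbinol) | COC(=O)[C@](C)(C(O)C=C)[C@H](O)[C@@H](OCc1ccccc1)CC(C)=C | intermediate
11 | methyl (1R,6S,7S)-6-(benzyloxy)-2,7-dihydroxy-1,4-dimethylcyclohept-3-ene-1-carboxylate (both C2 epimers) | COC(=O)[C@]1(C)C(O)C=C(C)C[C@H](OCc2ccccc2)[C@H]1O | intermediate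
12 | (1S,2R,7S)-7-(benzyloxy)-2-(hydroxymethyl)-2,5-dimethylcyclohept-4-ene-1,3-diol (both C3 epimers) | OC[C@]1(C)C(O)C=C(C)C[C@H](OCc2ccccc2)[C@H]1O | intermediate
13 | (5S,6S,7S)-5-(benzyloxy)-6-hydroxy-7-(hydroxymethyl)-3,7-dimethylcyclohept-2-en-1-one | OC[C@]1(C)C(=O)C=C(C)C[C@H](OCc2ccccc2)[C@H]1O | intermediate
14 | (5S,6S,7S)-5,6-bis(benzyloxy)-7-[(benzyloxy)methyl]-3,7-dimethylcyclohept-2-en-1-one | c1ccccc1COC[C@]2(C)C(=O)C=C(C)C[C@H](OCc3ccccc3)[C@H]2OCc4ccccc4 | intermediate
15 | (E)-pent-3-en-2-one | C/C=C/C(C)=O | starting material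
16 | (E)-2-(tert-butyldimethylsilyloxy)penta-1,3-diene | C=C(O[Si](C)(C)C(C)(C)C)/C=C/C | intermediate
17 | cis-fused bicycle lacking the C5–C11 bond (six-membered ring C1–C2–C3–C4–C10–C11, seven-membered ring C4–C5–C6–C7–C8–C9–C10): C1=C2 OTBS enol ether, C5 ketone, 7,8-bis(OBn), 14-OBn; H-4 cis to CH3-10, CH3-3 cis to C5; C3, C4, C6, C7, C8, C10 arranged as in 24 | c1ccccc1COC[C@]2(C)C(=O)[C@@H]3[C@H](C)C=C(O[Si](C)(C)C(C)(C)C)C[C@]3(C)C[C@H](OCc4ccccc4)[C@H]2OCc5ccccc5 | intermediate
18 | C5 alcohol of 17 (5-OH equatorial, cis to CH3-6, trans to C3; not isolated) | c1ccccc1COC[C@]2(C)[C@@H](O)[C@@H]3[C@H](C)C=C(O[Si](C)(C)C(C)(C)C)C[C@]3(C)C[C@H](OCc4ccccc4)[C@H]2OCc5ccccc5 | intermediate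
19 | bicyclic C5-hydroxy C1-ketone (as 18 with the enol ether hydrolysed) | c1ccccc1COC[C@]2(C)[C@@H](O)[C@@H]3[C@H](C)CC(=O)C[C@]3(C)C[C@H](OCc4ccccc4)[C@H]2OCc5ccccc5 | intermediate
20 | bicyclic C5-mesyloxy C1-ketone (mesylate of 19, same C5 configuration) | c1ccccc1COC[C@]2(C)[C@@H](OS(C)(=O)=O)[C@@H]3[C@H](C)CC(=O)C[C@]3(C)C[C@H](OCc4ccccc4)[C@H]2OCc5ccccc5 | intermediate
21 | potassium C1(11)-enolate of 20 (not isolated) | c1ccccc1COC[C@]2(C)[C@@H](OS(C)(=O)=O)[C@@H]3[C@H](C)CC([O-])=C[C@]3(C)C[C@H](OCc4ccccc4)[C@H]2OCc5ccccc5.[K+] | intermediate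
22 | 7,8-bis(benzyloxy)-14-(benzyloxy)longipinan-1-one, configured as 24 | c1ccccc1COC[C@]2(C)[C@H]3[C@@H]4[C@H](C)CC(=O)[C@H]3[C@]4(C)C[C@H](OCc5ccccc5)[C@H]2OCc6ccccc6 | intermediate
23 | 7,8,14-trihydroxylongipinan-1-one, configured as 24 | OC[C@]1(C)[C@H]2[C@@H]3[C@H](C)CC(=O)[C@H]2[C@]3(C)C[C@H](O)[C@H]1O | intermediate
24 | CNP0214984.1, (3R,4S,5S,6S,7S,8S,10R,11R)-7,8,14-tris(angeloyloxy)longipinan-1-one | C/C=C(/C)C(=O)OC[C@]1(C)[C@H]2[C@@H]3[C@H](C)CC(=O)[C@H]2[C@]3(C)C[C@H](OC(=O)/C(C)=C\C)[C@H]1OC(=O)/C(C)=C\C | target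

**Step count.** Total: 16 steps. Longest linear sequence: 15 steps (steps 1–9 and 11–16; step 10 is a one-step side branch).

**Steps most likely to fail, with fallbacks**

Step 14 (ring closure). The displacement at the neopentyl-type C5 may be too slow, so that ionisation or base-induced decomposition of the mesylate outruns the funnelling of the equilibrating enolates. The fallback replaces the equilibrating saturated-ketone enolates by an irreversibly formed, regiodefined cross-conjugated enolate and adds the C3 methyl only after the cyclobutane is closed. It sets out from 14 and comes back at 22. Thermal Diels–Alder reaction of 14 with commercial (E)-1-(dimethylamino)-3-(tert-butyldimethylsilyloxy)buta-1,3-diene (toluene, 80 °C) should give the amino silyl enol ether adduct F1. SmI2/H2O/Et3N reduction of the C5 ketone, then 1 M HCl (enol ether hydrolysis and loss of dimethylamine), should give the bicyclic 2-en-1-one C5 alcohol F2. MsCl/Et3N gives the enone mesylate F3. KN(SiMe3)2 (THF, −78 → 0 °C) deprotonates the only α′ position, C11, and the dienolate closes the cyclobutane to the tricyclic enone F4. Me2CuLi (Et2O, −78 → 0 °C; aq. NH4Cl) then delivers the C3 methyl to the enone face opposite the C10 methyl bridge and gives 22.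

Step 11 (Diels–Alder reaction). The β,β-disubstituted enone may engage the diene too slowly, so that protodesilylation of the diene competes, or endo and facial control may erode. The fallback is a stepwise polar annulation instead of a cycloaddition; it sets out from 14 and comes back at 17. Stoichiometric TiCl4 (CH2Cl2, −78 °C) promotes a Mukaiyama–Michael addition of the C11 terminus of 16 to C10 of 14; the resulting titanium enolate closes onto the pendant enone at C3 and, after work-up, should give the cis-fused bicyclic C1,C5-diketone F5. Kinetic deprotonation at the less hindered C2 (LiN(i-Pr)2, THF, −78 °C) and trapping with TBSCl return 17.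

Step 16 (tris-angeloylation). Acylation of the hindered C7 hydroxyl may stay incomplete, and the forcing conditions may isomerise angelate to tiglate. The fallback builds the (Z)-alkenes after esterification; it sets out from 23 and comes back at 24. Esterification of the three hydroxyls with the unhindered 2-[bis(2,2,2-trifluoroethoxy)phosphoryl]propanoic acid (DCC, DMAP, CH2Cl2) should give the tris(phosphonopropanoate) F6. Still–Gennari olefination with acetaldehyde (KN(SiMe3)2, 18-crown-6, THF, −78 °C) then forms the three (Z)-2-methylbut-2-enoates of 24.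

**Further compounds**

F1 | step 14 | Diels–Alder adduct of 14 with the aminosiloxy diene: cis-fused bicycle with C1=C2 OTBS enol ether, 3-NMe2 (either epimer), C5 ketone | c1ccccc1COC[C@]2(C)C(=O)[C@@H]3C(N(C)C)C=C(O[Si](C)(C)C(C)(C)C)C[C@]3(C)C[C@H](OCc4ccccc4)[C@H]2OCc5ccccc5
F2 | step 14 | cis-fused bicyclic 2-en-1-one with equatorial C5 hydroxyl (no C3 methyl) | c1ccccc1COC[C@]2(C)[C@@H](O)[C@@H]3C=CC(=O)C[C@]3(C)C[C@H](OCc4ccccc4)[C@H]2OCc5ccccc5
F3 | step 14 | C5 mesylate of F2 | c1ccccc1COC[C@]2(C)[C@@H](OS(C)(=O)=O)[C@@H]3C=CC(=O)C[C@]3(C)C[C@H](OCc4ccccc4)[C@H]2OCc5ccccc5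
F4 | step 14 | 7,8,14-tris(benzyloxy)-3-norlongipin-2-en-1-one (tricyclic enone lacking the C3 methyl) | c1ccccc1COC[C@]2(C)[C@H]3[C@@H]4C=CC(=O)[C@H]3[C@]4(C)C[C@H](OCc5ccccc5)[C@H]2OCc6ccccc6
F5 | step 11 | cis-fused bicyclic C1,C5-diketone (17 with the enol ether replaced by the C1 ketone) | c1ccccc1COC[C@]2(C)C(=O)[C@@H]3[C@H](C)CC(=O)C[C@]3(C)C[C@H](OCc4ccccc4)[C@H]2OCc5ccccc5
F6 | step 16 | 7,8,14-tris{2-[bis(2,2,2-trifluoroethoxy)phosphoryl]propanoyloxy}longipinan-1-one (phosphonate α-carbons unassigned) | CC(C(=O)OC[C@]1(C)[C@H]2[C@@H]3[C@H](C)CC(=O)[C@H]2[C@]3(C)C[C@H](OC(=O)C(C)P(=O)(OCC(F)(F)F)OCC(F)(F)F)[C@H]1OC(=O)C(C)P(=O)(OCC(F)(F)F)OCC(F)(F)F)P(=O)(OCC(F)(F)F)OCC(F)(F)F
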